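**Retrosynthetic overview**
1. Two Wittig disconnections (C11=C12 and C11′=C12′) split the C40 polyene into a C15 cis-5,6-diol phosphonium salt, a C10 central unit and a C15 5,8-furanoid phosphonium salt; a lipase mono-acetylation tells the two ends of the symmetric C10 diol apart.
2. Both end groups come from one epoxy aldehyde, made from achiral β-cyclocitral by Sharpless asymmetric epoxidation of β-cyclogeraniol (Ti(OiPr)4/D-tartrate); this fixes C5 (R) for both halves.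
3. Furanoid half: epoxy alkyne, Sonogashira enyne ester, i-Bu2AlH syn-SN2′ reduction to the (6R)-allenol, then AuCl3 5-endo cyclisation (allene axis sets C8′).
4. Diol half: Wharton transposition and ozonolysis give the (R)-α-silyloxy ketone; acetylide addition anti to the silyloxy group sets C6 (cis-diol); hydroalumination gives the 7E alkene.
5. Ring order: both cyclohexane rings are bought with β-cyclocitral; the oxirane is made in step 2 and opened in steps 7 and 16; the dihydrofuran is the only ring built, in step 8.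

Assumption: the Wittig steps 13 and 24 give the new disubstituted double bond as an E/Z mixture; polyenes 18, 19, 20 and 35 are named and drawn as all-E, and the hindered Z isomer is converged by the heating written into steps 15 and 24.

**Route**

Step 1
Reactants: 1 β-cyclocitral (2,6,6-trimethylcyclohex-1-ene-1-carbaldehyde)
Product: 2 β-cyclogeraniol [(2,6,6-trimethylcyclohex-1-en-1-yl)methanol]
Conditions: NaBH4, MeOH, 0 °C
Reagents that add atoms: none
Why: Carbonyl reduction by hydride goes 1,2 on the hindered enal and leaves the tetrasubstituted alkene alone; no stereocentre is formed.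

Step 2
Reactants: 2 β-cyclogeraniol
Product: 3 [(1R,6R)-2,2,6-trimethyl-7-oxabicyclo[4.1.0]heptan-1-yl]methanol
Conditions: Ti(OiPr)4 (10 mol%), D-(−)-diisopropyl tartrate (13 mol%), t-BuOOH (2 equiv, decane), 4 Å molecular sieves, CH2Cl2, −20 °C
Reagents that add atoms: tert-butyl hydroperoxide CC(C)(C)OO
Why: Sharpless asymmetric epoxidation with the Ti–D-tartrate catalyst delivers oxygen to the alkene face that gives the 5R,6S-type epoxide (carotenoid numbering), setting both ring stereocentres in one catalytic step.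

Step 3
Reactants: 3 [(1R,6R)-2,2,6-trimethyl-7-oxabicyclo[4.1.0]heptan-1-yl]methanol
Product: 4 (1S,6R)-2,2,6-trimethyl-7-oxabicyclo[4.1.0]heptane-1-carbaldehyde
Conditions: nPr4N[RuO4] (5 mol%), N-methylmorpholine N-oxide, 4 Å molecular sieves, CH2Cl2, rt
Reagents that add atoms: none
Why: Ley–Griffith oxidation is neutral, so the primary carbinol becomes the non-enolisable aldehyde without opening the epoxide (the descriptor at C1 changes by priority only).

Step 4
Reactants: 4 (1S,6R)-2,2,6-trimethyl-7-oxabicyclo[4.1.0]heptane-1-carbaldehyde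
Product: 5 (1R,6R)-1-ethynyl-2,2,6-trimethyl-7-oxabicyclo[4.1.0]heptane
Conditions: Ohira–Bestmann reagent, K2CO3, MeOH, 0 °C → rt
Reagents that add atoms: dimethyl (1-diazo-2-oxopropyl)phosphonate CC(=O)C(=[N+]=[N-])P(=O)(OC)OC
Why: Seyferth–Gilbert homologation (Ohira–Bestmann version) converts the aldehyde, which has no α-hydrogen to lose, into the terminal alkyne with the epoxide untouched.

Step 5
Reactants: 6 ethyl acetoacetate
Product: 7 ethyl (2E)-3-{[(trifluoromethyl)sulfonyl]oxy}but-2-enoate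
Conditions: Tf2O, aq. Me4NOH, hexanes, 5 °C → rt
Reagents that add atoms: trifluoromethanesulfonic anhydride FC(F)(F)S(=O)(=O)OS(=O)(=O)C(F)(F)F
Why: Enol triflation of the non-chelated tetramethylammonium enolate gives the E enol triflate, which fixes the later 9′E geometry.

Step 6
Reactants: 5 (1R,6R)-1-ethynyl-2,2,6-trimethyl-7-oxabicyclo[4.1.0]heptane; 7 ethyl (2E)-3-{[(trifluoromethyl)sulfonyl]oxy}but-2-enoate
Product: 8 ethyl (2E)-3-methyl-5-[(1R,6R)-2,2,6-trimethyl-7-oxabicyclo[4.1.0]heptan-1-yl]pent-2-en-4-ynoate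
Conditions: Pd(PPh3)4 (3 mol%), CuI (6 mol%), i-Pr2NH, THF, rt
Reagents that add atoms: none
Why: Sonogashira coupling, in which the electron-poor enol triflate adds quickly to zerovalent palladium with retention of alkene geometry while the hindered tetrasubstituted epoxide is left alone.

Step 7
Reactants: 8 ethyl (2E)-3-methyl-5-[(1R,6R)-2,2,6-trimethyl-7-oxabicyclo[4.1.0]heptan-1-yl]pent-2-en-4-ynoate
Product: 9 (2E)-5-[(2R)-2-hydroxy-2,6,6-trimethylcyclohexylidene]-3-methylpenta-2,4-dien-1-ol (allene axis R; the 5R,6R allenic end group with H-8 on the side of the 5-OH)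
Conditions: i-Bu2AlH (5 equiv), CH2Cl2, −78 → 0 °C; aq. potassium sodium tartrate
Reagents that add atoms: none
Why: After ester reduction, aluminium bound to the epoxide oxygen delivers hydride to C8 on the side of the breaking C6–O bond (syn-SN2′ reduction, as used for the neoxanthin/peridinin allene end group), so the epoxide configuration is relayed into the R allene axis with C9 anti to the 5-oxygen.

Step 8
Reactants: 9 (2E)-5-[(2R)-2-hydroxy-2,6,6-trimethylcyclohexylidene]-3-methylpenta-2,4-dien-1-ol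
Product: 10 (2E)-3-[(2S,7aR)-4,4,7a-trimethyl-2,4,5,6,7,7a-hexahydro-1-benzofuran-2-yl]but-2-en-1-ol
Conditions: AuCl3 (2 mol%), THF, rt
Reagents that add atoms: none
Why: Gold-catalysed 5-endo cycloisomerisation of the α-hydroxyallene, in which the 5-OH adds to C8 in the plane of the C6 substituents, so the allene axis becomes the new C8 centre (S, side chain cis to the 7a-methyl) while C5 is unchanged.

Step 9
Reactants: 10 (2E)-3-[(2S,7aR)-4,4,7a-trimethyl-2,4,5,6,7,7a-hexahydro-1-benzofuran-2-yl]but-2-en-1-ol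
Product: 12 {(2E)-3-[(2S,7aR)-4,4,7a-trimethyl-2,4,5,6,7,7a-hexahydro-1-benzofuran-2-yl]but-2-en-1-yl}(triphenyl)phosphonium bromide, via allylic bromide 11 (not isolated)
Conditions: CBr4, PPh3, 2,6-lutidine (0.2 equiv), CH2Cl2, −20 °C; then PPh3, rt
Reagents that add atoms: carbon tetrabromide BrC(Br)(Br)Br; triphenylphosphine c1ccc(cc1)P(c1ccccc1)c1ccccc1
Why: Appel bromination of the primary allylic alcohol followed by SN2 quaternisation of PPh3 stays neutral, so the acid-labile bis-allylic ether centre C8 is not epimerised.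

Step 10
Reactants: 13 (2E,4E,6E)-2,7-dimethylocta-2,4,6-trienedial
Product: 14 (2E,4E,6E)-2,7-dimethylocta-2,4,6-triene-1,8-diol
Conditions: NaBH4, MeOH/THF, 0 °C
Reagents that add atoms: none
Why: Carbonyl reduction of both aldehydes by hydride without touching the triene.

Step 11
Reactants: 14 (2E,4E,6E)-2,7-dimethylocta-2,4,6-triene-1,8-diol
Product: 15 (2E,4E,6E)-8-hydroxy-2,7-dimethylocta-2,4,6-trien-1-yl acetate
Conditions: immobilised Candida antarctica lipase B (Novozym 435), vinyl acetate (1.3 equiv), THF/t-BuOMe, 25 °C, stopped at maximum mono-acetate (diol and diacetate recycled)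
Reagents that add atoms: vinyl acetate CC(=O)OC=C
Why: Lipase-catalysed irreversible transesterification acetylates one of the two equivalent primary allylic hydroxyls under neutral conditions, so the two ends of the C10 unit become different and can be coupled one after the other.

Step 12
Reactants: 15 (2E,4E,6E)-8-hydroxy-2,7-dimethylocta-2,4,6-trien-1-yl acetate
Product: 16 (2E,4E,6E)-2,7-dimethyl-8-oxoocta-2,4,6-trien-1-yl acetate
Conditions: activated MnO2, CH2Cl2, rt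
Reagents that add atoms: none
Why: Allylic oxidation by MnO2 gives the trienal and leaves the acetate alone.

Step 13
Reactants: 12 {(2E)-3-[(2S,7aR)-4,4,7a-trimethyl-2,4,5,6,7,7a-hexahydro-1-benzofuran-2-yl]but-2-en-1-yl}(triphenyl)phosphonium bromide; 16 (2E,4E,6E)-2,7-dimethyl-8-oxoocta-2,4,6-trien-1-yl acetate
Product: 18 (2E,4E,6E,8E,10E)-2,7-dimethyl-11-[(2S,7aR)-4,4,7a-trimethyl-2,4,5,6,7,7a-hexahydro-1-benzofuran-2-yl]dodeca-2,4,6,8,10-pentaen-1-yl acetate, via phosphonium ylide 17 (not isolated)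
Conditions: 1,2-epoxybutane/CH2Cl2 (3:1), 60 °C, 20 h, N2, dark
Reagents that add atoms: none
Why: Wittig olefination with the ylide generated under neutral conditions (bromide opens epoxybutane to the alkoxide base) builds C11′=C12′ without cleaving the acetate or epimerising C8′.

Step 14
Reactants: 18 (2E,4E,6E,8E,10E)-2,7-dimethyl-11-[(2S,7aR)-4,4,7a-trimethyl-2,4,5,6,7,7a-hexahydro-1-benzofuran-2-yl]dodeca-2,4,6,8,10-pentaen-1-yl acetate
Product: 19 (2E,4E,6E,8E,10E)-2,7-dimethyl-11-[(2S,7aR)-4,4,7a-trimethyl-2,4,5,6,7,7a-hexahydro-1-benzofuran-2-yl]dodeca-2,4,6,8,10-pentaen-1-ol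
Conditions: K2CO3 (0.2 equiv), MeOH/THF, 0 °C → rt
Reagents that add atoms: none
Why: Base-catalysed transesterification (methanolysis) removes the acetate under conditions the furanoid ether tolerates.

Step 15
Reactants: 19 (2E,4E,6E,8E,10E)-2,7-dimethyl-11-[(2S,7aR)-4,4,7a-trimethyl-2,4,5,6,7,7a-hexahydro-1-benzofuran-2-yl]dodeca-2,4,6,8,10-pentaen-1-ol
Product: 20 (2E,4E,6E,8E,10E)-2,7-dimethyl-11-[(2S,7aR)-4,4,7a-trimethyl-2,4,5,6,7,7a-hexahydro-1-benzofuran-2-yl]dodeca-2,4,6,8,10-pentaenal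
Conditions: activated MnO2, CH2Cl2, rt; then heptane, 80 °C, 1 h
Reagents that add atoms: none
Why: MnO2 oxidation of the polyenyl allylic alcohol gives the C25 polyenal, and the short heating converges the hindered 11′Z isomer to E.

Step 16
Reactants: 4 (1S,6R)-2,2,6-trimethyl-7-oxabicyclo[4.1.0]heptane-1-carbaldehyde
Product: 22 (1R)-1,3,3-trimethyl-2-methylidenecyclohexan-1-ol, via epoxy hydrazone 21 (not isolated)
Conditions: N2H4·H2O (3 equiv), AcOH (0.2 equiv), MeOH, 0 °C → rt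
Reagents that add atoms: none
Why: Wharton transposition, in which the epoxy hydrazone fragments with loss of N2 to the exocyclic alkene and the tertiary alcohol; the C5–O bond is never broken, so C5 stays R while the C6 centre is deliberately erased.

Step 17
Reactants: 22 (1R)-1,3,3-trimethyl-2-methylidenecyclohexan-1-ol
Product: 23 triethyl{[(1R)-1,3,3-trimethyl-2-methylidenecyclohexyl]oxy}silane
Conditions: Et3SiOTf, 2,6-lutidine, CH2Cl2, −78 → 0 °C
Reagents that add atoms: triethylsilyl trifluoromethanesulfonate CC[Si](CC)(CC)OS(=O)(=O)C(F)(F)F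
Why: Silylation of the hindered tertiary alcohol with the silyl triflate installs a non-chelating group that later directs the ketone addition.

Step 18
Reactants: 23 triethyl{[(1R)-1,3,3-trimethyl-2-methylidenecyclohexyl]oxy}silane
Product: 25 (2R)-2,6,6-trimethyl-2-[(triethylsilyl)oxy]cyclohexan-1-one, via ozonide 24 (not isolated)
Conditions: O3, CH2Cl2, −78 °C; then PPh3, −78 °C → rt
Reagents that add atoms: ozone [O-][O+]=O
Why: Ozonolysis of the only alkene with reductive work-up gives a ketone that has no α-hydrogen, so the C5 centre cannot epimerise.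

Step 19
Reactants: 26 (2E)-3-methylpent-2-en-4-yn-1-ol
Product: 27 tert-butyl(dimethyl){[(2E)-3-methylpent-2-en-4-yn-1-yl]oxy}silane
Conditions: t-BuMe2SiCl, imidazole, DMF, 0 °C → rt
Reagents that add atoms: tert-butyl(chloro)dimethylsilane CC(C)(C)[Si](C)(C)Cl
Why: Standard silylation protects the primary alcohol so that only the alkyne C–H is deprotonated in the next step.

Step 20
Reactants: 27 tert-butyl(dimethyl){[(2E)-3-methylpent-2-en-4-yn-1-yl]oxy}silane; 25 (2R)-2,6,6-trimethyl-2-[(triethylsilyl)oxy]cyclohexan-1-one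
Product: 29 (1R,2R)-1-[(3E)-5-{[tert-butyl(dimethyl)silyl]oxy}-3-methylpent-3-en-1-yn-1-yl]-2,6,6-trimethyl-2-[(triethylsilyl)oxy]cyclohexan-1-ol, via lithium acetylide 28 (not isolated)
Conditions: n-BuLi, THF, −78 °C; then 25, −78 → −20 °C; sat. NH4Cl at −40 °C
Reagents that add atoms: none
Why: 1,2-Addition of the slim acetylide to the non-enolisable ketone follows the polar Felkin–Anh model (axial attack anti to the axial α-silyloxy group), so the alkynyl group ends up trans to OSi and the new C6 hydroxyl cis to the C5 oxygen.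

Step 21
Reactants: 29 (1R,2R)-1-[(3E)-5-{[tert-butyl(dimethyl)silyl]oxy}-3-methylpent-3-en-1-yn-1-yl]-2,6,6-trimethyl-2-[(triethylsilyl)oxy]cyclohexan-1-ol
Product: 30 (1S,2R)-1-[(1E,3E)-5-{[tert-butyl(dimethyl)silyl]oxy}-3-methylpenta-1,3-dien-1-yl]-2,6,6-trimethyl-2-[(triethylsilyl)oxy]cyclohexan-1-ol
Conditions: NaAlH2(OCH2CH2OMe)2 (3 equiv), THF, 0 °C → rt; aq. potassium sodium tartrate
Reagents that add atoms: none
Why: trans-Hydroalumination of the propargylic alkoxide, with hydride delivered from the oxygen-bound aluminium, gives only the 7E alkene and leaves both stereocentres alone (the C1 descriptor changes by priority only).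

Step 22
Reactants: 30 (1S,2R)-1-[(1E,3E)-5-{[tert-butyl(dimethyl)silyl]oxy}-3-methylpenta-1,3-dien-1-yl]-2,6,6-trimethyl-2-[(triethylsilyl)oxy]cyclohexan-1-ol
Product: 31 (1S,2R)-1-[(1E,3E)-5-hydroxy-3-methylpenta-1,3-dien-1-yl]-2,6,6-trimethylcyclohexane-1,2-diol
Conditions: Bu4NF (4 equiv), THF, 0 → 40 °C
Reagents that add atoms: none
Why: Fluoride-mediated desilylation removes both silyl ethers under mildly basic conditions that the acid-labile tertiary allylic diol tolerates.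

Step 23
Reactants: 31 (1S,2R)-1-[(1E,3E)-5-hydroxy-3-methylpenta-1,3-dien-1-yl]-2,6,6-trimethylcyclohexane-1,2-diol
Product: 33 {(2E,4E)-5-[(1S,2R)-1,2-dihydroxy-2,6,6-trimethylcyclohexyl]-3-methylpenta-2,4-dien-1-yl}(triphenyl)phosphonium bromide, via dienyl bromide 32 (not isolated)
Conditions: CBr4 (1.1 equiv), PPh3 (1.15 equiv), 2,6-lutidine (0.3 equiv), CH2Cl2, −30 °C; then PPh3 (1.5 equiv), −30 °C → rt
Reagents that add atoms: carbon tetrabromide BrC(Br)(Br)Br; triphenylphosphine c1ccc(cc1)P(c1ccccc1)c1ccccc1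
Why: Appel bromination picks the unhindered primary allylic hydroxyl over the two hindered tertiary ones, and SN2 capture by PPh3 in the same flask forms the salt before the dienyl bromide can ionise.

Step 24
Reactants: 33 {(2E,4E)-5-[(1S,2R)-1,2-dihydroxy-2,6,6-trimethylcyclohexyl]-3-methylpenta-2,4-dien-1-yl}(triphenyl)phosphonium bromide; 20 (2E,4E,6E,8E,10E)-2,7-dimethyl-11-[(2S,7aR)-4,4,7a-trimethyl-2,4,5,6,7,7a-hexahydro-1-benzofuran-2-yl]dodeca-2,4,6,8,10-pentaenal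
Product: 35 (5R,6S,5′R,8′S)-5′,8′-epoxy-5,6,5′,8′-tetrahydro-β,β-carotene-5,6-diol (all-E; CNP0378030.2), via phosphonium ylide 34 (not isolated)
Conditions: 1,2-epoxybutane/EtOH (1:1), 70 °C, 20 h, N2, dark; then heptane/EtOAc, 75 °C, 2 h; crystallise
Reagents that add atoms: none
Why: Wittig olefination under neutral epoxybutane conditions forms C11=C12 with the free diol and the furanoid ether intact, and the heating turns the hindered 11Z isomer into the all-E polyene with all four stereocentres carried in unchanged.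

**Compound list**
1 | β-cyclocitral (2,6,6-trimethylcyclohex-1-ene-1-carbaldehyde) | CC1=C(C=O)C(C)(C)CCC1 | starting material
2 | β-cyclogeraniol [(2,6,6-trimethylcyclohex-1-en-1-yl)methanol] | CC1=C(CO)C(C)(C)CCC1 | intermediate
3 | [(1R,6R)-2,2,6-trimethyl-7-oxabicyclo[4.1.0]heptan-1-yl]methanol | OC[C@@]12O[C@]1(C)CCCC2(C)C | intermediate
4 | (1S,6R)-2,2,6-trimethyl-7-oxabicyclo[4.1.0]heptane-1-carbaldehyde | O=C[C@@]12O[C@]1(C)CCCC2(C)C | intermediate
5 | (1R,6R)-1-ethynyl-2,2,6-trimethyl-7-oxabicyclo[4.1.0]heptane | C#C[C@@]12O[C@]1(C)CCCC2(C)C | intermediate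
6 | ethyl acetoacetate (ethyl 3-oxobutanoate) | CCOC(=O)CC(C)=O | starting material
7 | ethyl (2E)-3-{[(trifluoromethyl)sulfonyl]oxy}but-2-enoate | CCOC(=O)/C=C(\C)OS(=O)(=O)C(F)(F)F | intermediate
8 | ethyl (2E)-3-methyl-5-[(1R,6R)-2,2,6-trimethyl-7-oxabicyclo[4.1.0]heptan-1-yl]pent-2-en-4-ynoate | CCOC(=O)/C=C(\C)C#C[C@@]12O[C@]1(C)CCCC2(C)C | intermediate
9 | (2E)-5-[(2R)-2-hydroxy-2,6,6-trimethylcyclohexylidene]-3-methylpenta-2,4-dien-1-ol, allene axis R | C[C@@]1(O)CCCC(C)(C)C1=[C@@]=C([H])/C(C)=C/CO | intermediate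
10 | (2E)-3-[(2S,7aR)-4,4,7a-trimethyl-2,4,5,6,7,7a-hexahydro-1-benzofuran-2-yl]but-2-en-1-ol | OC\C=C(/C)[C@@H]1C=C2C(C)(C)CCC[C@@]2(C)O1 | intermediate
11 | (2S,7aR)-2-[(2E)-4-bromobut-2-en-2-yl]-4,4,7a-trimethyl-2,4,5,6,7,7a-hexahydro-1-benzofuran | BrC\C=C(/C)[C@@H]1C=C2C(C)(C)CCC[C@@]2(C)O1 | intermediate
12 | {(2E)-3-[(2S,7aR)-4,4,7a-trimethyl-2,4,5,6,7,7a-hexahydro-1-benzofuran-2-yl]but-2-en-1-yl}(triphenyl)phosphonium bromide | [Br-].C(\C=C(/C)[C@@H]1C=C2C(C)(C)CCC[C@@]2(C)O1)[P+](c1ccccc1)(c1ccccc1)c1ccccc1 | intermediate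
13 | (2E,4E,6E)-2,7-dimethylocta-2,4,6-trienedial | O=C/C(C)=C/C=C/C=C(\C)C=O | starting material
14 | (2E,4E,6E)-2,7-dimethylocta-2,4,6-triene-1,8-diol | OC/C(C)=C/C=C/C=C(\C)CO | intermediate
15 | (2E,4E,6E)-8-hydroxy-2,7-dimethylocta-2,4,6-trien-1-yl acetate | CC(=O)OC/C(C)=C/C=C/C=C(\C)CO | intermediate
16 | (2E,4E,6E)-2,7-dimethyl-8-oxoocta-2,4,6-trien-1-yl acetate | CC(=O)OC/C(C)=C/C=C/C=C(\C)C=O | intermediate
17 | ylide of 12, triphenyl{(2E)-3-[(2S,7aR)-4,4,7a-trimethyl-2,4,5,6,7,7a-hexahydro-1-benzofuran-2-yl]but-2-en-1-ylidene}phosphorane | [CH-](\C=C(/C)[C@@H]1C=C2C(C)(C)CCC[C@@]2(C)O1)[P+](c1ccccc1)(c1ccccc1)c1ccccc1 | intermediate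
18 | (2E,4E,6E,8E,10E)-2,7-dimethyl-11-[(2S,7aR)-4,4,7a-trimethyl-2,4,5,6,7,7a-hexahydro-1-benzofuran-2-yl]dodeca-2,4,6,8,10-pentaen-1-yl acetate | CC(=O)OC/C(C)=C/C=C/C=C(C)/C=C/C=C(\C)[C@@H]1C=C2C(C)(C)CCC[C@@]2(C)O1 | intermediate
19 | (2E,4E,6E,8E,10E)-2,7-dimethyl-11-[(2S,7aR)-4,4,7a-trimethyl-2,4,5,6,7,7a-hexahydro-1-benzofuran-2-yl]dodeca-2,4,6,8,10-pentaen-1-ol | OC/C(C)=C/C=C/C=C(C)/C=C/C=C(\C)[C@@H]1C=C2C(C)(C)CCC[C@@]2(C)O1 | intermediate
20 | (2E,4E,6E,8E,10E)-2,7-dimethyl-11-[(2S,7aR)-4,4,7a-trimethyl-2,4,5,6,7,7a-hexahydro-1-benzofuran-2-yl]dodeca-2,4,6,8,10-pentaenal | O=C/C(C)=C/C=C/C=C(C)/C=C/C=C(\C)[C@@H]1C=C2C(C)(C)CCC[C@@]2(C)O1 | intermediate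
21 | (E)-{[(1R,6R)-2,2,6-trimethyl-7-oxabicyclo[4.1.0]heptan-1-yl]methylidene}hydrazine (hydrazone of 4) | N/N=C/[C@@]12O[C@]1(C)CCCC2(C)C | intermediate
22 | (1R)-1,3,3-trimethyl-2-methylidenecyclohexan-1-ol | C[C@@]1(O)CCCC(C)(C)C1=C | intermediate
23 | triethyl{[(1R)-1,3,3-trimethyl-2-methylidenecyclohexyl]oxy}silane | C[C@@]1(O[Si](CC)(CC)CC)CCCC(C)(C)C1=C | intermediate
24 | (6R)-6,10,10-trimethyl-6-[(triethylsilyl)oxy]-1,2,4-trioxaspiro[4.5]decane (ozonide, spiro centre unassigned) | C[C@@]1(O[Si](CC)(CC)CC)CCCC(C)(C)C12OCOO2 | intermediate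
25 | (2R)-2,6,6-trimethyl-2-[(triethylsilyl)oxy]cyclohexan-1-one | C[C@@]1(O[Si](CC)(CC)CC)CCCC(C)(C)C1=O | intermediate
26 | (2E)-3-methylpent-2-en-4-yn-1-ol | C#C/C(C)=C/CO | starting material
27 | tert-butyl(dimethyl){[(2E)-3-methylpent-2-en-4-yn-1-yl]oxy}silane | C#C/C(C)=C/CO[Si](C)(C)C(C)(C)C | intermediate
28 | lithium acetylide of 27 | [Li]C#C/C(C)=C/CO[Si](C)(C)C(C)(C)C | intermediate
29 | (1R,2R)-1-[(3E)-5-{[tert-butyl(dimethyl)silyl]oxy}-3-methylpent-3-en-1-yn-1-yl]-2,6,6-trimethyl-2-[(triethylsilyl)oxy]cyclohexan-1-ol | CC(C)(C)[Si](C)(C)OC/C=C(\C)C#C[C@]1(O)C(C)(C)CCC[C@@]1(C)O[Si](CC)(CC)CC | intermediate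
30 | (1S,2R)-1-[(1E,3E)-5-{[tert-butyl(dimethyl)silyl]oxy}-3-methylpenta-1,3-dien-1-yl]-2,6,6-trimethyl-2-[(triethylsilyl)oxy]cyclohexan-1-ol | CC(C)(C)[Si](C)(C)OC/C=C(C)/C=C/[C@]1(O)C(C)(C)CCC[C@@]1(C)O[Si](CC)(CC)CC | intermediate
31 | (1S,2R)-1-[(1E,3E)-5-hydroxy-3-methylpenta-1,3-dien-1-yl]-2,6,6-trimethylcyclohexane-1,2-diol | OC/C=C(C)/C=C/[C@]1(O)C(C)(C)CCC[C@@]1(C)O | intermediate
32 | (1S,2R)-1-[(1E,3E)-5-bromo-3-methylpenta-1,3-dien-1-yl]-2,6,6-trimethylcyclohexane-1,2-diol | BrC/C=C(C)/C=C/[C@]1(O)C(C)(C)CCC[C@@]1(C)O | intermediate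
33 | {(2E,4E)-5-[(1S,2R)-1,2-dihydroxy-2,6,6-trimethylcyclohexyl]-3-methylpenta-2,4-dien-1-yl}(triphenyl)phosphonium bromide | [Br-].C(/C=C(C)/C=C/[C@]1(O)C(C)(C)CCC[C@@]1(C)O)[P+](c1ccccc1)(c1ccccc1)c1ccccc1 | intermediate
34 | ylide of 33, triphenyl{(2E,4E)-5-[(1S,2R)-1,2-dihydroxy-2,6,6-trimethylcyclohexyl]-3-methylpenta-2,4-dien-1-ylidene}phosphorane | [CH-](/C=C(C)/C=C/[C@]1(O)C(C)(C)CCC[C@@]1(C)O)[P+](c1ccccc1)(c1ccccc1)c1ccccc1 | intermediate
35 | (5R,6S,5′R,8′S)-5′,8′-epoxy-5,6,5′,8′-tetrahydro-β,β-carotene-5,6-diol (all-E) | CC(/C=C/C=C(C)/C=C/[C@]1(O)C(C)(C)CCC[C@@]1(C)O)=C\C=C\C=C(C)\C=C\C=C(/C)[C@@H]1C=C2C(C)(C)CCC[C@@]2(C)O1 | target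

**Totals**
Total step count: 24.
Longest linear sequence: 12 steps (1, 2, 3, 4, 6, 7, 8, 9, 13, 14, 15, 24, from β-cyclocitral 1 to 35).

**Steps most likely to fail, with fallbacks**

Step 7 (sense and cleanliness of the hydride SN2′ delivery). If the hydride is not delivered cleanly syn, allene epimers result and step 8 turns them into C8′ epimers. The fallback leaves the allene route at aldehyde 4 and comes back at 10, bypassing steps 4 to 8. Horner–Wadsworth–Emmons reaction of 4 with triethyl 3-methyl-4-phosphonobut-2-enoate (n-BuLi, THF/DMPU, −78 → 0 °C) gives ethyl (2E,4E)-3-methyl-5-[(1S,6R)-2,2,6-trimethyl-7-oxabicyclo[4.1.0]heptan-1-yl]penta-2,4-dienoate F1. Reduction with i-Bu2AlH (CH2Cl2, −78 °C) gives (2E,4E)-3-methyl-5-[(1S,6R)-2,2,6-trimethyl-7-oxabicyclo[4.1.0]heptan-1-yl]penta-2,4-dien-1-ol F2. Pyridinium p-toluenesulfonate (5 mol%, CH2Cl2, 0 °C) then triggers the classical 5,6-epoxide to 5,8-furanoid rearrangement. This gives 10 together with its C2 epimer (2E)-3-[(2R,7aR)-4,4,7a-trimethyl-2,4,5,6,7,7a-hexahydro-1-benzofuran-2-yl]but-2-en-1-ol F3. The two are separated by chromatography, and F3 is re-equilibrated with the same acid and recycled. This path is not stereoselective at C8′ (roughly 1:1), so it trades selectivity for precedent.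

Step 20 (facial selectivity of the acetylide addition that sets C6). If the trans-diol isomer dominates, the cis-diol is made by osmylation instead of carbonyl addition, setting out from 22 and coming back at 31. OsO4/TMEDA (1 equiv, CH2Cl2, −78 °C, then ethylenediamine) adds to the exocyclic alkene syn to the hydrogen-bonding tertiary hydroxyl and gives (1R,2R)-1-(hydroxymethyl)-2,6,6-trimethylcyclohexane-1,2-diol F4. TEMPO (cat.)/PhI(OAc)2 oxidises only the primary hydroxyl to (1S,2R)-1,2-dihydroxy-2,6,6-trimethylcyclohexane-1-carbaldehyde F5. The neutral stabilised ylide Ph3P=CHC(O)CH3 (toluene, 80 °C) gives (3E)-4-[(1S,2R)-1,2-dihydroxy-2,6,6-trimethylcyclohexyl]but-3-en-2-one F6. Horner–Wadsworth–Emmons reaction with triethyl phosphonoacetate (NaH, THF; the 9Z isomer is removed) gives ethyl (2E,4E)-5-[(1S,2R)-1,2-dihydroxy-2,6,6-trimethylcyclohexyl]-3-methylpenta-2,4-dienoate F7. Reduction with i-Bu2AlH (THF, −78 → 0 °C) gives 31.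

Step 23 (dienyl bromide next to the tertiary allylic diol; ionisation or semipinacol shift before the phosphine captures it). The fallback reverses the polarity of the last coupling, setting out from 31 and 19 and coming back at 35. TEMPO (cat.)/PhI(OAc)2 (CH2Cl2, NaHCO3) oxidises 31 to (2E,4E)-5-[(1S,2R)-1,2-dihydroxy-2,6,6-trimethylcyclohexyl]-3-methylpenta-2,4-dienal F8, in which the diol is no longer next to a leaving group. Alcohol 19 is converted with CBr4/PPh3 (CH2Cl2, −30 °C) into (2S,7aR)-2-[(2E,4E,6E,8E,10E)-12-bromo-6,11-dimethyldodeca-2,4,6,8,10-pentaen-2-yl]-4,4,7a-trimethyl-2,4,5,6,7,7a-hexahydro-1-benzofuran F9. More PPh3 in the same flask gives {(2E,4E,6E,8E,10E)-2,7-dimethyl-11-[(2S,7aR)-4,4,7a-trimethyl-2,4,5,6,7,7a-hexahydro-1-benzofuran-2-yl]dodeca-2,4,6,8,10-pentaen-1-yl}(triphenyl)phosphonium bromide F10. In 1,2-epoxybutane/EtOH at 70 °C this gives the C25 phosphonium ylide F11, which reacts with F8 to give 35 after the same thermal isomerisation as in step 24.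

**Further compounds**
F1 | step 7 | ethyl (2E,4E)-3-methyl-5-[(1S,6R)-2,2,6-trimethyl-7-oxabicyclo[4.1.0]heptan-1-yl]penta-2,4-dienoate | CCOC(=O)/C=C(C)/C=C/[C@@]12O[C@]1(C)CCCC2(C)C
F2 | step 7 | (2E,4E)-3-methyl-5-[(1S,6R)-2,2,6-trimethyl-7-oxabicyclo[4.1.0]heptan-1-yl]penta-2,4-dien-1-ol | OC/C=C(C)/C=C/[C@@]12O[C@]1(C)CCCC2(C)C
F3 | step 7 | (2E)-3-[(2R,7aR)-4,4,7a-trimethyl-2,4,5,6,7,7a-hexahydro-1-benzofuran-2-yl]but-2-en-1-ol | OC\C=C(/C)[C@H]1C=C2C(C)(C)CCC[C@@]2(C)O1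
F4 | step 20 | (1R,2R)-1-(hydroxymethyl)-2,6,6-trimethylcyclohexane-1,2-diol | OC[C@]1(O)C(C)(C)CCC[C@@]1(C)O
F5 | step 20 | (1S,2R)-1,2-dihydroxy-2,6,6-trimethylcyclohexane-1-carbaldehyde | O=C[C@]1(O)C(C)(C)CCC[C@@]1(C)O
F6 | step 20 | (3E)-4-[(1S,2R)-1,2-dihydroxy-2,6,6-trimethylcyclohexyl]but-3-en-2-one | CC(=O)/C=C/[C@]1(O)C(C)(C)CCC[C@@]1(C)O
F7 | step 20 | ethyl (2E,4E)-5-[(1S,2R)-1,2-dihydroxy-2,6,6-trimethylcyclohexyl]-3-methylpenta-2,4-dienoate | CCOC(=O)/C=C(C)/C=C/[C@]1(O)C(C)(C)CCC[C@@]1(C)O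
F8 | step 23 | (2E,4E)-5-[(1S,2R)-1,2-dihydroxy-2,6,6-trimethylcyclohexyl]-3-methylpenta-2,4-dienal | O=C/C=C(C)/C=C/[C@]1(O)C(C)(C)CCC[C@@]1(C)O
F9 | step 23 | (2S,7aR)-2-[(2E,4E,6E,8E,10E)-12-bromo-6,11-dimethyldodeca-2,4,6,8,10-pentaen-2-yl]-4,4,7a-trimethyl-2,4,5,6,7,7a-hexahydro-1-benzofuran | BrC/C(C)=C/C=C/C=C(C)/C=C/C=C(\C)[C@@H]1C=C2C(C)(C)CCC[C@@]2(C)O1
F10 | step 23 | {(2E,4E,6E,8E,10E)-2,7-dimethyl-11-[(2S,7aR)-4,4,7a-trimethyl-2,4,5,6,7,7a-hexahydro-1-benzofuran-2-yl]dodeca-2,4,6,8,10-pentaen-1-yl}(triphenyl)phosphonium bromide | [Br-].C(/C(C)=C/C=C/C=C(C)/C=C/C=C(\C)[C@@H]1C=C2C(C)(C)CCC[C@@]2(C)O1)[P+](c1ccccc1)(c1ccccc1)c1ccccc1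
F11 | step 23 | ylide of F10, triphenyl{(2E,4E,6E,8E,10E)-2,7-dimethyl-11-[(2S,7aR)-4,4,7a-trimethyl-2,4,5,6,7,7a-hexahydro-1-benzofuran-2-yl]dodeca-2,4,6,8,10-pentaen-1-ylidene}phosphorane | [CH-](/C(C)=C/C=C/C=C(C)/C=C/C=C(\C)[C@@H]1C=C2C(C)(C)CCC[C@@]2(C)O1)[P+](c1ccccc1)(c1ccccc1)c1ccccc1
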